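## Retrosynthetic overview

- The last step is hydrogenolysis of thirteen benzyl ethers; before it, both rings D are closed in a single two-directional operation.
- The strategy rests on ring D: its hydroxyls sit on D2, D4 and D6 (phloroglucinol pattern), D1 carries the ether oxygen to ring C, D5 carries ring E and D3 is CH. Ring D is therefore a folded triketide substituted on two of its methylene carbons, and it is cut at D5–D6 and at D1–D2.
- This leaves a core bis(aryloxyacetate) of rings A, B and C (it brings D1, D6 and the ether oxygen) and two molecules of a 4-aryl-3-oxobutanoate (it brings ring E and D2 to D5). The crowded D1–O ether and the D5–ring E biaryl bond arrive ready-made in the two components.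
- Rings B and C both come from a 4-bromo-3,5-dioxygenated benzaldehyde. The formyl group activates the bromide for Ullmann ether coupling and is then converted into the phenol by Baeyer–Villiger oxidation. Ring A enters as 3,5-bis(benzyloxy)phenol.
- Ring order: rings A, B, C and E are used as preformed arenes; the two rings D are formed last and together.

Key step: step 14

Remarks on the chemistry:
- The bromo-dimethoxybenzaldehyde, 3,5-bis(benzyloxy)phenol, methyl bromoacetate, 2,4,6-trihydroxybenzaldehyde and ethyl diazoacetate are taken as purchased.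
- The keto ester is used as its ethyl ester, because its alkoxide is lost in the ring closure.
- The ring closure is run at the alkoxide level and not with excess amide base, since complete deprotonation would enolise the ester that has to be attacked.
- No compound of the route has a configurationally stable stereocentre. The enol ether intermediate is an E/Z mixture and the doubly acylated carbons of the dioxo ester intermediate are enolisable, so no descriptors are given.

## Route

Step 1
Reactants: 1 4-bromo-3,5-dimethoxybenzaldehyde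
Product: 2 4-bromo-3,5-dihydroxybenzaldehyde
Conditions: BBr3, CH2Cl2, −78 °C to rt; then H2O
Reagents that add atoms: none
Why: Lewis acid cleavage of aryl methyl ethers (BBr3 demethylation) proceeds through aryloxyboron species that water hydrolyses, and the formyl group and the aryl bromide should be returned unchanged after the hydrolytic work-up.

Step 2
Reactants: 2 4-bromo-3,5-dihydroxybenzaldehyde
Product: 3 4-bromo-3,5-bis(methoxymethoxy)benzaldehyde
Conditions: NaH, MOMCl, DMF, 0 °C to rt
Reagents that add atoms: chloromethyl methyl ether, COCCl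
Why: Williamson-type O-alkylation of the two phenoxides (MOM protection) should give acetals that withstand base, copper catalysis and peracid and can later be removed with acid in the presence of benzyl ethers.

Step 3
Reactants: 3 4-bromo-3,5-bis(methoxymethoxy)benzaldehyde; 4 3,5-bis(benzyloxy)phenol
Product: 5 4-[3,5-bis(benzyloxy)phenoxy]-3,5-bis(methoxymethoxy)benzaldehyde
Conditions: CuI (10 mol %), picolinic acid (20 mol %), K3PO4, DMSO, 90 °C, argon
Reagents that add atoms: none
Why: Copper-catalysed Ullmann diaryl ether synthesis should work because the para-formyl group activates the C–Br bond, the phenol is unhindered and electron-rich, and the picolinate ligand is suited to bromides with two ortho substituents.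

Step 4
Reactants: 5 4-[3,5-bis(benzyloxy)phenoxy]-3,5-bis(methoxymethoxy)benzaldehyde
Product: 7 4-[3,5-bis(benzyloxy)phenoxy]-3,5-bis(methoxymethoxy)phenol, via aryl formate 6 (not isolated)
Conditions: mCPBA, CH2Cl2, 0 °C to rt; then K2CO3 (cat.), MeOH, rt
Reagents that add atoms: 3-chloroperoxybenzoic acid, OOC(=O)c1cccc(Cl)c1
Why: Baeyer–Villiger oxidation of an electron-rich benzaldehyde (Dakin-type) should proceed with aryl migration, which the three oxygen substituents on the migrating ring favour over hydride migration, and methanolysis of the formate then frees the phenol.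

Step 5
Reactants: 7 4-[3,5-bis(benzyloxy)phenoxy]-3,5-bis(methoxymethoxy)phenol
Product: 8 5-(benzyloxy)-2-[3,5-bis(benzyloxy)phenoxy]-1,3-bis(methoxymethoxy)benzene
Conditions: BnBr, K2CO3, DMF, rt
Reagents that add atoms: benzyl bromide, BrCc1ccccc1
Why: Williamson ether synthesis on an unhindered phenoxide should fix the future ring B hydroxyl as a benzyl ether.

Step 6
Reactants: 8 5-(benzyloxy)-2-[3,5-bis(benzyloxy)phenoxy]-1,3-bis(methoxymethoxy)benzene
Product: 9 5-(benzyloxy)-2-[3,5-bis(benzyloxy)phenoxy]benzene-1,3-diol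
Conditions: conc. HCl (cat.), MeOH/THF, 50 °C, argon
Reagents that add atoms: none
Why: Acid-catalysed acetal exchange with methanol should remove both MOM groups while benzyl ethers and the diaryl ether stay intact.

Step 7
Reactants: 2 4-bromo-3,5-dihydroxybenzaldehyde
Product: 10 3,5-bis(benzyloxy)-4-bromobenzaldehyde
Conditions: BnBr, K2CO3, DMF, 60 °C
Reagents that add atoms: benzyl bromide, BrCc1ccccc1
Why: Williamson ether synthesis should convert both phenols into benzyl ethers and give the ring C building block.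

Step 8
Reactants: 9 5-(benzyloxy)-2-[3,5-bis(benzyloxy)phenoxy]benzene-1,3-diol; 10 3,5-bis(benzyloxy)-4-bromobenzaldehyde (2.4 equiv)
Product: 11 5-(benzyloxy)-2-[3,5-bis(benzyloxy)phenoxy]-1,3-bis[2,6-bis(benzyloxy)-4-formylphenoxy]benzene
Conditions: CuI (20 mol %), picolinic acid (40 mol %), K3PO4, DMSO, 100 °C, argon
Reagents that add atoms: none
Why: Twofold copper-catalysed Ullmann diaryl ether coupling should attach both rings C because the bromide is activated by its para-formyl group and the two equivalent phenols of the diol are electron-rich.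

Step 9
Reactants: 11 5-(benzyloxy)-2-[3,5-bis(benzyloxy)phenoxy]-1,3-bis[2,6-bis(benzyloxy)-4-formylphenoxy]benzene
Product: 13 5-(benzyloxy)-2-[3,5-bis(benzyloxy)phenoxy]-1,3-bis[2,6-bis(benzyloxy)-4-hydroxyphenoxy]benzene, via bis(aryl formate) 12 (not isolated)
Conditions: mCPBA (2.5 equiv), CH2Cl2, 0 °C to rt; then K2CO3 (cat.), MeOH/THF, rt
Reagents that add atoms: 3-chloroperoxybenzoic acid, OOC(=O)c1cccc(Cl)c1
Why: Twofold Baeyer–Villiger (Dakin-type) oxidation of the two 3,4,5-trioxygenated benzaldehyde rings should proceed with aryl migration, and methanolysis of the formates then gives the two phenols para to the ether oxygen on rings C.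

Step 10
Reactants: 13 5-(benzyloxy)-2-[3,5-bis(benzyloxy)phenoxy]-1,3-bis[2,6-bis(benzyloxy)-4-hydroxyphenoxy]benzene; 14 methyl bromoacetate (2.5 equiv)
Product: 15 5-(benzyloxy)-2-[3,5-bis(benzyloxy)phenoxy]-1,3-bis[2,6-bis(benzyloxy)-4-(2-methoxy-2-oxoethoxy)phenoxy]benzene
Conditions: K2CO3, acetone, 50 °C
Reagents that add atoms: none
Why: Williamson O-alkylation of the two unhindered phenoxides with an α-bromo ester should give the core bis(aryloxyacetate), which already contains the D1–O bonds.

Step 11
Reactants: 16 2,4,6-trihydroxybenzaldehyde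
Product: 17 2,4,6-tris(benzyloxy)benzaldehyde
Conditions: BnBr, K2CO3, DMF, 60 °C
Reagents that add atoms: benzyl bromide, BrCc1ccccc1
Why: Williamson ether synthesis should benzylate all three phenols, with warming to overcome the hydrogen bonding of the two ortho hydroxyls to the formyl group.

Step 12
Reactants: 17 2,4,6-tris(benzyloxy)benzaldehyde
Product: 19 2-[2,4,6-tris(benzyloxy)phenyl]acetaldehyde, via enol ether 18 (not isolated)
Conditions: Ph3P(CH2OMe)Cl, KOt-Bu, THF, 0 °C to rt; then 2 M HCl, THF, rt
Reagents that add atoms: (methoxymethyl)triphenylphosphonium chloride, COC[P+](c1ccccc1)(c1ccccc1)c1ccccc1.[Cl-]; water, O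
Why: Wittig methoxymethylenation with a reactive non-stabilised ylide followed by mild acid hydrolysis of the enol ether is a standard one-carbon homologation of an aldehyde and should tolerate the benzyl ethers.

Step 13
Reactants: 19 2-[2,4,6-tris(benzyloxy)phenyl]acetaldehyde; 20 ethyl diazoacetate
Product: 21 ethyl 3-oxo-4-[2,4,6-tris(benzyloxy)phenyl]butanoate
Conditions: SnCl2 (10 mol %), CH2Cl2, rt
Reagents that add atoms: none
Why: Roskamp reaction, in which Lewis acid-promoted addition of the diazo ester to the aldehyde is followed by a 1,2-hydride shift with loss of N2, should give the β-keto ester directly from the aliphatic aldehyde.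

Step 14
Reactants: 15 5-(benzyloxy)-2-[3,5-bis(benzyloxy)phenoxy]-1,3-bis[2,6-bis(benzyloxy)-4-(2-methoxy-2-oxoethoxy)phenoxy]benzene; 21 ethyl 3-oxo-4-[2,4,6-tris(benzyloxy)phenyl]butanoate (5 equiv, as its dilithio dianion)
Product: 23 5-(benzyloxy)-2-[3,5-bis(benzyloxy)phenoxy]-1,3-bis{2,6-bis(benzyloxy)-4-[2,4,6-trihydroxy-3-(2,4,6-tris(benzyloxy)phenyl)phenoxy]phenoxy}benzene, via bis(dioxo ester) 22 (not isolated)
Conditions: 21, LiN(i-Pr)2 (10 equiv), THF, −78 to 0 °C; add 15, −78 to 0 °C; then t-BuOH, KOt-Bu (6 equiv), 50 °C, argon; degassed aq. HCl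
Reagents that add atoms: none
Why: The dilithio dianion of 21 should attack each methyl ester of 15 through its benzylic γ-carbon by addition–elimination (bond D5–D6), as in the known γ-acylation of acetoacetate dianions by esters, and the excess dianion takes up the acidic proton between the two ketones of the resulting 4-aryl-6-aryloxy-3,5-dioxohexanoate arms of 22. After the change to KOt-Bu/t-BuOH the chain ionises reversibly, and the minor dienolate that is deprotonated at the aryloxymethyl carbon while the ester is still un-enolised closes each ring D by a 6-(enolendo)-exo-trig Claisen acyl substitution (bond D1–D2); the cyclohexane-1,3,5-trione then tautomerises to the phenoxide form of the arene, which draws all equilibria forward. The closest known reactions are the alkoxide-mediated Claisen cyclisation of δ-keto esters to cyclohexane-1,3-diones and the base-mediated closure of 3,5-dioxohexanoate esters to phloroglucinol. No stereocentre is formed. The step needs γ- over α-acylation, which the dianion secures because its last-formed benzylic carbanion is the reactive site, and carbon over oxygen ring closure (arene, not 4-hydroxy-2-pyranone); the latter is secured by ring E on the central carbon, which disfavours the chelated U-shaped diketonate and turns both chain ends to the same side (helped by the potassium counter-ion), and by the reversibility of lactone formation under alkoxide against the irreversible aromatisation. Complete deprotonation with excess amide base is avoided on purpose, because an enolate next to the ester would switch off the electrophile.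

Step 15
Reactants: 23 5-(benzyloxy)-2-[3,5-bis(benzyloxy)phenoxy]-1,3-bis{2,6-bis(benzyloxy)-4-[2,4,6-trihydroxy-3-(2,4,6-tris(benzyloxy)phenyl)phenoxy]phenoxy}benzene
Product: 24 5-hydroxy-2-(3,5-dihydroxyphenoxy)-1,3-bis{2,6-dihydroxy-4-[2,4,6-trihydroxy-3-(2,4,6-trihydroxyphenyl)phenoxy]phenoxy}benzene (CNP0227063.0)
Conditions: H2 (1 atm), Pd(OH)2/C, THF/MeOH, rt, degassed solvents
Reagents that add atoms: none
Why: Heterogeneous catalytic hydrogenolysis should cleave all thirteen benzyl aryl ethers while diaryl ethers, the biaryl bonds and the arene rings are inert under these conditions.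

## Compound list

1 | 4-bromo-3,5-dimethoxybenzaldehyde | O=Cc1cc(OC)c(Br)c(OC)c1 | starting material
2 | 4-bromo-3,5-dihydroxybenzaldehyde | O=Cc1cc(O)c(Br)c(O)c1 | intermediate
3 | 4-bromo-3,5-bis(methoxymethoxy)benzaldehyde | O=Cc1cc(OCOC)c(Br)c(OCOC)c1 | intermediate
4 | 3,5-bis(benzyloxy)phenol | Oc1cc(OCc2ccccc2)cc(OCc2ccccc2)c1 | starting material
5 | 4-[3,5-bis(benzyloxy)phenoxy]-3,5-bis(methoxymethoxy)benzaldehyde | c1c(OCc2ccccc2)cc(OCc2ccccc2)cc1Oc1c(OCOC)cc(C=O)cc1OCOC | intermediate
6 | 4-[3,5-bis(benzyloxy)phenoxy]-3,5-bis(methoxymethoxy)phenyl formate (not isolated) | c1c(OCc2ccccc2)cc(OCc2ccccc2)cc1Oc1c(OCOC)cc(OC=O)cc1OCOC | intermediate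
7 | 4-[3,5-bis(benzyloxy)phenoxy]-3,5-bis(methoxymethoxy)phenol | c1c(OCc2ccccc2)cc(OCc2ccccc2)cc1Oc1c(OCOC)cc(O)cc1OCOC | intermediate
8 | 5-(benzyloxy)-2-[3,5-bis(benzyloxy)phenoxy]-1,3-bis(methoxymethoxy)benzene | c1c(OCc2ccccc2)cc(OCc2ccccc2)cc1Oc1c(OCOC)cc(OCc2ccccc2)cc1OCOC | intermediate
9 | 5-(benzyloxy)-2-[3,5-bis(benzyloxy)phenoxy]benzene-1,3-diol (rings A and B) | c1c(OCc2ccccc2)cc(OCc2ccccc2)cc1Oc1c(O)cc(OCc2ccccc2)cc1O | intermediate
10 | 3,5-bis(benzyloxy)-4-bromobenzaldehyde | O=Cc1cc(OCc2ccccc2)c(Br)c(OCc2ccccc2)c1 | intermediate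
11 | core dialdehyde: 5-(benzyloxy)-2-[3,5-bis(benzyloxy)phenoxy]-1,3-bis[2,6-bis(benzyloxy)-4-formylphenoxy]benzene | c1c(OCc2ccccc2)cc(OCc2ccccc2)cc1Oc1c(Oc2c(OCc3ccccc3)cc(C=O)cc2OCc2ccccc2)cc(OCc2ccccc2)cc1Oc1c(OCc2ccccc2)cc(C=O)cc1OCc1ccccc1 | intermediate
12 | core bis(aryl formate): 5-(benzyloxy)-2-[3,5-bis(benzyloxy)phenoxy]-1,3-bis[2,6-bis(benzyloxy)-4-(formyloxy)phenoxy]benzene (not isolated) | c1c(OCc2ccccc2)cc(OCc2ccccc2)cc1Oc1c(Oc2c(OCc3ccccc3)cc(OC=O)cc2OCc2ccccc2)cc(OCc2ccccc2)cc1Oc1c(OCc2ccccc2)cc(OC=O)cc1OCc1ccccc1 | intermediate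
13 | core bisphenol: 5-(benzyloxy)-2-[3,5-bis(benzyloxy)phenoxy]-1,3-bis[2,6-bis(benzyloxy)-4-hydroxyphenoxy]benzene | c1c(OCc2ccccc2)cc(OCc2ccccc2)cc1Oc1c(Oc2c(OCc3ccccc3)cc(O)cc2OCc2ccccc2)cc(OCc2ccccc2)cc1Oc1c(OCc2ccccc2)cc(O)cc1OCc1ccccc1 | intermediate
14 | methyl bromoacetate | COC(=O)CBr | starting material
15 | core bis(aryloxyacetate) dimethyl ester: 5-(benzyloxy)-2-[3,5-bis(benzyloxy)phenoxy]-1,3-bis[2,6-bis(benzyloxy)-4-(2-methoxy-2-oxoethoxy)phenoxy]benzene | c1c(OCc2ccccc2)cc(OCc2ccccc2)cc1Oc1c(Oc2c(OCc3ccccc3)cc(OCC(=O)OC)cc2OCc2ccccc2)cc(OCc2ccccc2)cc1Oc1c(OCc2ccccc2)cc(OCC(=O)OC)cc1OCc1ccccc1 | intermediate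
16 | 2,4,6-trihydroxybenzaldehyde | O=Cc1c(O)cc(O)cc1O | starting material
17 | 2,4,6-tris(benzyloxy)benzaldehyde | O=Cc1c(OCc2ccccc2)cc(OCc2ccccc2)cc1OCc1ccccc1 | intermediate
18 | 1,3,5-tris(benzyloxy)-2-(2-methoxyethenyl)benzene, E/Z mixture (not isolated) | COC=Cc1c(OCc2ccccc2)cc(OCc2ccccc2)cc1OCc1ccccc1 | intermediate
19 | 2-[2,4,6-tris(benzyloxy)phenyl]acetaldehyde | O=CCc1c(OCc2ccccc2)cc(OCc2ccccc2)cc1OCc1ccccc1 | intermediate
20 | ethyl diazoacetate | CCOC(=O)C=[N+]=[N-] | starting material
21 | ethyl 3-oxo-4-[2,4,6-tris(benzyloxy)phenyl]butanoate | CCOC(=O)CC(=O)Cc1c(OCc2ccccc2)cc(OCc2ccccc2)cc1OCc1ccccc1 | intermediate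
22 | core bis(dioxo ester): as 15, with each OCH2CO2Me arm replaced by OCH2–CO–CH[2,4,6-tris(benzyloxy)phenyl]–CO–CH2–CO2Et (not isolated) | c1c(OCc2ccccc2)cc(OCc2ccccc2)cc1Oc1c(Oc2c(OCc3ccccc3)cc(OCC(=O)C(C(=O)CC(=O)OCC)c3c(OCc4ccccc4)cc(OCc4ccccc4)cc3OCc3ccccc3)cc2OCc2ccccc2)cc(OCc2ccccc2)cc1Oc1c(OCc2ccccc2)cc(OCC(=O)C(C(=O)CC(=O)OCC)c2c(OCc3ccccc3)cc(OCc3ccccc3)cc2OCc2ccccc2)cc1OCc1ccccc1 | intermediate
23 | tridecabenzyl ether with both rings D as free triols: 5-(benzyloxy)-2-[3,5-bis(benzyloxy)phenoxy]-1,3-bis{2,6-bis(benzyloxy)-4-[2,4,6-trihydroxy-3-(2,4,6-tris(benzyloxy)phenyl)phenoxy]phenoxy}benzene | c1c(OCc2ccccc2)cc(OCc2ccccc2)cc1Oc1c(Oc2c(OCc3ccccc3)cc(Oc3c(O)cc(O)c(-c4c(OCc5ccccc5)cc(OCc5ccccc5)cc4OCc4ccccc4)c3O)cc2OCc2ccccc2)cc(OCc2ccccc2)cc1Oc1c(OCc2ccccc2)cc(Oc2c(O)cc(O)c(-c3c(OCc4ccccc4)cc(OCc4ccccc4)cc3OCc3ccccc3)c2O)cc1OCc1ccccc1 | intermediate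
24 | CNP0227063.0: 5-hydroxy-2-(3,5-dihydroxyphenoxy)-1,3-bis{2,6-dihydroxy-4-[2,4,6-trihydroxy-3-(2,4,6-trihydroxyphenyl)phenoxy]phenoxy}benzene | Oc1cc(O)cc(Oc2c(Oc3c(O)cc(Oc4c(O)cc(O)c(-c5c(O)cc(O)cc5O)c4O)cc3O)cc(O)cc2Oc2c(O)cc(Oc3c(O)cc(O)c(-c4c(O)cc(O)cc4O)c3O)cc2O)c1 | target

## Step count

Total step count: 15.
Longest linear sequence: 11 steps (steps 1, 2, 3, 4, 5, 6, 8, 9, 10, 14, 15).

## Steps most likely to fail

**1. Step 14 (key step).** Three processes may defeat it: proton transfer from the aryloxyacetate to the dianion in place of acylation; ring closure through oxygen, or no closure at all if the chain rests as an unreactive polyenolate; and air oxidation of the phloroglucinol anions. The fallback separates the two bond formations and sets out from 13. Alkylation of 13 with 2-chloro-N-methoxy-N-methylacetamide (K2CO3, NaI, DMF) should give the core bis(N-methoxy-N-methylamide) F1, in which each OCH2CO2Me arm of 15 is replaced by OCH2C(=O)N(OMe)Me. The dianion of 21 (LiN(i-Pr)2, THF, −78 to 0 °C) should add to F1 and stop at the chelated tetrahedral adduct, so that neither proton transfer from the product nor premature ring closure interferes. Acidic work-up then gives 22 as an isolated and purified compound. In a separate operation 22 is cyclised with NaOMe in MeOH/toluene at reflux, where any lactone formed by oxygen attack is reopened by methoxide and the chain is funnelled into the arene. The fallback comes back to the route at 23.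

**2. Step 8.** Copper insertion into the bromide flanked by two benzyloxy groups may be slow, so that the reaction stalls after one arylation or reductive loss of bromine takes over. The fallback replaces the metal-catalysed coupling by nucleophilic aromatic substitution on a fluoride and sets out from 10 and 9. Compound 10 is converted with HC(OMe)3 and TsOH in MeOH into 3,5-bis(benzyloxy)-4-bromobenzaldehyde dimethyl acetal F2. Bromine–lithium exchange (n-BuLi, THF, −78 °C) and quenching with N-fluorobenzenesulfonimide should give 3,5-bis(benzyloxy)-4-fluorobenzaldehyde dimethyl acetal F3, which aqueous HCl hydrolyses to 3,5-bis(benzyloxy)-4-fluorobenzaldehyde F4. Diol 9 and F4 (Cs2CO3, DMSO, 110 °C) should then give 11 by twofold addition–elimination para to the formyl group, where the route is rejoined.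

**3. Step 9.** The peracid may attack the electron-rich rings A and B (ring hydroxylation and quinone formation) in competition with the Baeyer–Villiger oxidation of the two formyl groups. The fallback moves the oxidation to the monomer, before rings A and B are present, and sets out from 10. Treatment of 10 with mCPBA in CH2Cl2 should give 3,5-bis(benzyloxy)-4-bromophenyl formate F5, and methanolysis (K2CO3, MeOH) gives 3,5-bis(benzyloxy)-4-bromophenol F6. Alkylation of F6 with 14 (K2CO3, acetone) gives methyl 2-[3,5-bis(benzyloxy)-4-bromophenoxy]acetate F7. Palladium-catalysed C–O coupling of diol 9 with F7 (Pd(OAc)2, 2-di-tert-butylphosphino-2′,4′,6′-triisopropylbiphenyl, K3PO4, toluene, 100 °C), which is suited to electron-rich hindered bromides, should then give 15 directly. Compounds 11 and 13 are bypassed and the route is rejoined at 15.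

## Further compounds

F1 | step 14 | core bis(N-methoxy-N-methylamide): 5-(benzyloxy)-2-[3,5-bis(benzyloxy)phenoxy]-1,3-bis{2,6-bis(benzyloxy)-4-[2-(methoxy(methyl)amino)-2-oxoethoxy]phenoxy}benzene | c1c(OCc2ccccc2)cc(OCc2ccccc2)cc1Oc1c(Oc2c(OCc3ccccc3)cc(OCC(=O)N(C)OC)cc2OCc2ccccc2)cc(OCc2ccccc2)cc1Oc1c(OCc2ccccc2)cc(OCC(=O)N(C)OC)cc1OCc1ccccc1
F2 | step 8 | 3,5-bis(benzyloxy)-4-bromobenzaldehyde dimethyl acetal | COC(OC)c1cc(OCc2ccccc2)c(Br)c(OCc2ccccc2)c1
F3 | step 8 | 3,5-bis(benzyloxy)-4-fluorobenzaldehyde dimethyl acetal | COC(OC)c1cc(OCc2ccccc2)c(F)c(OCc2ccccc2)c1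
F4 | step 8 | 3,5-bis(benzyloxy)-4-fluorobenzaldehyde | O=Cc1cc(OCc2ccccc2)c(F)c(OCc2ccccc2)c1
F5 | step 9 | 3,5-bis(benzyloxy)-4-bromophenyl formate | O=COc1cc(OCc2ccccc2)c(Br)c(OCc2ccccc2)c1
F6 | step 9 | 3,5-bis(benzyloxy)-4-bromophenol | Oc1cc(OCc2ccccc2)c(Br)c(OCc2ccccc2)c1
F7 | step 9 | methyl 2-[3,5-bis(benzyloxy)-4-bromophenoxy]acetate | COC(=O)COc1cc(OCc2ccccc2)c(Br)c(OCc2ccccc2)c1
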